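## Structural features

The target is a flavanone of the dihydroflavonol type: benzene ring A is fused along C4a–C8a to the pyranone ring C (O1, C2, C3, C4), and ring B, a 3-hydroxy-4-methoxyphenyl group, is attached to C2. Ring A carries oxygen on four adjacent carbons (O1 on C8a, free hydroxyls on C5 and C6, a methyl ether on C7), so that C8 is its only C–H. The stereocentres C2 and C3 are neighbours, both R, with the C2 aryl group and the C3 methoxy group trans, which is the diequatorial and more stable arrangement. The β-aryloxy ketone is the fragile part: once C3 is enolised the C2–O1 bond can open (retro-oxa-Michael) and erase C2, C3 can epimerise or be dehydrogenated to the flavonol, and the 5,6-dihydroxy-7-methoxy ring is oxidised to an ortho-quinone by air in base. The carbon skeleton is simple; the real difficulty is to tell six oxygens apart (O3, O7 and O4' end as methyl ethers, O5, O6 and O3' as free hydroxyls) and to set the trans C2/C3 pair in the absolute sense on a ring that tolerates neither strong base nor strong Lewis acid. The key step uses the fact that C4 is a carbonyl carbon bonded only to C4a and C3: it can be brought in as carbon monoxide between an aryl iodide carbon (C4a) and an alkyne carbon (C3), while the phenol oxygen next to the iodide becomes O1 and closes ring C on C2. The same C4 carbonyl, peri to O5, is afterwards the handle that distinguishes O5 from O7 on a ring A building block that must be symmetric for the iodination to be unambiguous.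

## Logic of the disconnections

22 from 21: the three O–CH2Ph bonds at O5, O6 and O3' are cut last. Hydrogenolysis is neutral, so the air-sensitive triol and the two stereocentres appear only at the very end and never meet acid or base. The demand is that the benzylic C2–O1 bond and the C3 methyl ether survive.

21 from 20: the O–CH3 bond at C3 is cut. This reduces the problem to a trans α-ketol, a well-known compound class. The forward step must alkylate a hindered hydroxyl without a base able to enolise C3.

20 from 17 (through 18 and 19): the C3–O bond is cut. C3 is α to the ketone, so oxygen can be delivered to an enol ether. One stereocentre is removed and the remaining one (C2) controls it. Enolisation must not open the C2–O1 bond and the oxidant must come from the face away from the aryl group.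

17 from 15 (through 16): the C2–H and C3–H bonds are cut, giving a planar compound without stereocentres. The forward step must distinguish the two faces of a β-aryl, β-aryloxy enone, and any over-reduction at C4 must be reversible.

15 from 14 from 13: the three O–benzyl bonds of 15 are traced to free hydroxyls in 14, and these to one O–CH3 (O5) and two O–benzyl bonds (O6, O3') in 13. The reason is that O5 and O7 have to carry the same group in the ring A building block, and only the C4 carbonyl of 13 can tell them apart, by chelation. A ring A block with three methyl ethers would leave the O5/O6 against O7 distinction to a late, only partly chelation-controlled demethylation next to the C3 methyl ether. With benzyl on the future O6 the problem shrinks to one chelation-controlled cleavage on a flat compound. The demand is a Lewis acid that removes the chelated methyl ether and the benzyl ethers but leaves O7–CH3 and O4'–CH3 alone.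

13 from 5, 9 and 10: the bonds C4–C4a, C3–C4 and O1–C2 are cut and ring C is opened. Three fragments of low complexity result, none with a stereocentre. The forward step needs carbonylative instead of direct coupling and a six- instead of a five-membered closure.

5 from 4 from 2 from 1: the C–I bond is cut, then the aryl C–O bond of the phenol (the aryl carbon bore the formyl group in 2, via 3), then the O–benzyl bond. 4 has a mirror plane, so both positions ortho to its hydroxyl are the same and only one iodide can form. The demand is mono-iodination.

9 from 7 and 8, 7 from 6: the alkyne is cut between its two carbons, the terminal one coming from 8, then the O–benzyl bond. The forward step needs only mild base.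

## Other disconnections considered

Alternative 1: The cut is C2–C3 together with the C3–OMe bond. In the forward sense Rh2(OAc)4 would turn the ring A diazoketone A1 into a rhodium carbene and methanol would add to give an oxonium ylide. A chiral phosphoric acid would activate aldehyde 7 so that the ylide is trapped in an aldol-type addition before it collapses by proton shift, giving the syn adduct A2 with no ring formed.
- In its favour: the C3 methyl ether is made together with the C3–O bond, so no base-sensitive α-ketol is alkylated; this is better than the chosen plan. Both stereocentres would come from one catalytic step, and ring B enters as 7 without homologation.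
- Against it here: A1 needs a doubly ortho-substituted aroyl chloride and a diazomethane-type reagent. Simple O–H insertion competes with trapping, and stereocontrol with such a hindered aryl diazoketone is uncertain. Ring C must then be closed by O1–C2 bond formation with inversion at an electron-rich benzylic carbinol, where ionisation would blur C2. A2 also carries three methyl ethers on ring A, so the O5/O6 against O7 problem would fall on a finished flavanone.
- Comparison: in structure it is more convergent at the stereocentres and equal in ring A supply. In mechanism it depends on intercepting a transient ylide, whereas the chosen plan uses a robust palladium carbonylation followed by separately precedented steps. In step economy it would be about three steps shorter after the key step, a real advantage if the stereocontrol and the ring A deprotection could be solved.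

Alternative 2: The cut is C4a–C5 and C8–C8a, so ring A itself is built. Heating cyclobutenone A3 would open it to a vinylketene, which adds to siloxyalkyne A4 in a [2+2] sense. The new cyclobutenone opens again, and the dienylketene closes by 6π electrocyclisation and tautomerises to phenol A5.
- In its favour: every ring A oxygen is differentiated from the start (free O5, benzyl on O6, methyl on O7, silyl on the future O1). This is better than the chosen plan, which needs a deprotection and reprotection pair. The regiochemistry of the benzannulation is dictated by the mechanism and is equal in reliability to the symmetric iodination used here.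
- Against it here: A4 holds three contiguous oxygenated carbons, two of them stereocentres, and an ynol silyl ether, and needs a long asymmetric synthesis of its own. A3 is a labile 4-alkoxycyclobutenone. After the key step C4 still has to be oxidised and ring C closed with inversion at C2, under four different protecting groups.
- Comparison: in structure it solves the ring A problem most cleanly. In mechanism it is a metal-free pericyclic cascade of good predictability. In step economy it is clearly worse, since the effort moves into A4 and the route would be several steps longer.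

Alternative 3: The cut is O1–C8a. Anodic two-electron oxidation of catechol ketone A6 would give acyl ortho-quinone A7. Its C8a, conjugated to both the C5 quinone carbonyl and the C4 ketone, would be attacked by the C2 hydroxyl (6-endo-trig), and tautomerisation would return the catechol in A8.
- In its favour: the 5,6-dihydroxy-7-methoxy pattern emerges directly from the ring closure, with no ring A protecting groups and no selective dealkylation; this is better than the chosen plan. C2 reacts with retention, the oxidant is electric current, and A8 would be one hydrogenolysis from 22, a shorter endgame.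
- Against it here: A8 is more electron-rich than A6 and would be oxidised further at the same potential. A7 has other electrophilic positions and can add solvent. A6 is an anti β-hydroxy-α-methoxy ketone prone to retro-aldol cleavage and needs its own asymmetric synthesis. The precedent for this oxa-Michael closure to a flavanone is thinner than for the carbonylative annulation.
- Comparison: in structure and step count after the key step it is the equal or the better of the chosen plan. In mechanism it is less predictable (over-oxidation, site selectivity), and the supply of A6 cancels much of the saving.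

Key step: step 6

Remark: the sense of induction of the carbene ligand in step 9 cannot be predicted with certainty for this substrate, so the ligand enantiomer is specified by its outcome (2S) and not by its own descriptor. The descriptor at C2 changes from S (17, 18) to R (20 to 22) only because C3 gains oxygen; the spatial arrangement is unchanged.

## Steps

Step 1
Reactants: 1 syringaldehyde (4-hydroxy-3,5-dimethoxybenzaldehyde)
Product: 2 4-(benzyloxy)-3,5-dimethoxybenzaldehyde
Conditions: BnBr, K2CO3, DMF, 60 °C
Reagents that add atoms: benzyl bromide, BrCc1ccccc1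
Why: Williamson ether synthesis; the phenol flanked by two methoxy groups is hindered but acidic, so a dipolar aprotic solvent and mild heating should give complete O-alkylation. The benzyl group marks the future O6 as an oxygen that is set free later, while the two methoxy groups keep the ring symmetric.

Step 2
Reactants: 2 4-(benzyloxy)-3,5-dimethoxybenzaldehyde
Product: 4 4-(benzyloxy)-3,5-dimethoxyphenol, via aryl formate 3 (not isolated)
Conditions: mCPBA, CH2Cl2, 0 °C to rt; aq. NaHCO3 wash; then K2CO3 (cat.), MeOH, rt
Reagents that add atoms: meta-chloroperbenzoic acid, OOC(=O)c1cccc(Cl)c1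
Why: Dakin-type Baeyer–Villiger oxidation; in the peracid adduct the electron-rich trialkoxyaryl group migrates in preference to hydrogen and gives formate 3, which is methanolysed to the phenol under catalytic carbonate.

Step 3
Reactants: 4 4-(benzyloxy)-3,5-dimethoxyphenol
Product: 5 4-(benzyloxy)-2-iodo-3,5-dimethoxyphenol
Conditions: NIS (1.0 equiv), TsOH·H2O (cat.), MeCN, −20 to 0 °C, dark
Reagents that add atoms: N-iodosuccinimide, O=C1CCC(=O)N1I
Why: Electrophilic aromatic iodination; the para position is blocked and the two ortho positions are equivalent by the mirror plane of 4, so only one mono-iodide can form. One equivalent of reagent at low temperature should hold back the second iodination.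

Step 4
Reactants: 6 isovanillin (3-hydroxy-4-methoxybenzaldehyde)
Product: 7 3-(benzyloxy)-4-methoxybenzaldehyde
Conditions: BnBr, K2CO3, DMF, rt
Reagents that add atoms: benzyl bromide, BrCc1ccccc1
Why: Williamson ether synthesis of an unhindered phenol; the ring B hydroxyl is masked for the carbonate, the amine and the palladium chemistry that follow.

Step 5
Reactants: 7 3-(benzyloxy)-4-methoxybenzaldehyde; 8 dimethyl (1-diazo-2-oxopropyl)phosphonate
Product: 9 2-(benzyloxy)-4-ethynyl-1-methoxybenzene
Conditions: K2CO3, MeOH, rt
Reagents that add atoms: none
Why: Ohira–Bestmann modification of the Seyferth–Gilbert homologation; methoxide removes the acetyl group of 8, the diazomethylphosphonate anion adds to the aldehyde, and loss of phosphate and nitrogen followed by a 1,2-hydrogen shift of the alkylidene carbene gives the terminal alkyne. The conditions are mild enough for the benzyl ether and an electron-rich aryl aldehyde.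

Step 6
Reactants: 5 4-(benzyloxy)-2-iodo-3,5-dimethoxyphenol; 9 2-(benzyloxy)-4-ethynyl-1-methoxybenzene; 10 carbon monoxide
Product: 13 6-(benzyloxy)-2-[3-(benzyloxy)-4-methoxyphenyl]-5,7-dimethoxy-4H-chromen-4-one, via ortho-hydroxyaryl ynone 11 (not isolated), via beta-amino enone 12 (not isolated)
Conditions: PdCl2(PPh3)2 (5 mol %), Et2NH, CO (20 bar), 120 °C, autoclave, no copper salt
Reagents that add atoms: none
Why: PdCl2(PPh3)2 is reduced in the flask to zerovalent palladium, which inserts into the C–I bond of 5; CO insertion gives the aroylpalladium iodide, and alkyne 9, deprotonated by diethylamine at the metal, is transferred and reductively eliminated to give ynone 11 (bonds C4–C4a and C3–C4). Diethylamine adds to 11 to give the β-amino enone 12, and the ortho hydroxyl then displaces the amine at the same carbon by addition–elimination, which forms O1–C2 and closes ring C. The closest known reaction type is the palladium-catalysed carbonylative coupling of 2-iodophenols with terminal alkynes to chromones and flavones, a carbonylative Sonogashira-type coupling followed by cyclisation. Ring C closes in the six-membered mode, formally 6-endo-dig on 11 (6-endo-trig on 12), with oxygen attacking the β-carbon of the ynone. No stereocentre is formed. Two selectivities are needed: carbonylative over direct coupling (which would end in a 2-arylbenzofuran) is secured by CO pressure and the absence of copper, and six- over five-membered closure (flavone, not aurone) by the secondary amine, whose conjugate addition fixes C2 as the site of C–O bond formation. In the substrate, the mirror symmetry of 4 guarantees that iodine, and with it C4a, sits between the hydroxyl and a methoxy group, and the benzyl and methyl ethers are inert to the conditions.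

Step 7
Reactants: 13 6-(benzyloxy)-2-[3-(benzyloxy)-4-methoxyphenyl]-5,7-dimethoxy-4H-chromen-4-one
Product: 14 5,6-dihydroxy-2-(3-hydroxy-4-methoxyphenyl)-7-methoxy-4H-chromen-4-one
Conditions: BCl3 (6 equiv), C6HMe5 (pentamethylbenzene), CH2Cl2, −78 to 0 °C; then H2O/THF, 40 °C
Reagents that add atoms: none
Why: Lewis-acid ether cleavage; BCl3 removes both benzyl ethers (the benzyl cation is trapped by pentamethylbenzene) and, through the six-membered chelate with the C4 carbonyl, the peri methyl ether at O5, whereas the non-chelated methyl ethers at O7 and O4' should survive at or below 0 °C. The carbonyl thus tells O5 from O7 on a flat compound with no stereocentre to lose, and the warm aqueous stage breaks the boron chelate.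

Step 8
Reactants: 14 5,6-dihydroxy-2-(3-hydroxy-4-methoxyphenyl)-7-methoxy-4H-chromen-4-one
Product: 15 5,6-bis(benzyloxy)-2-[3-(benzyloxy)-4-methoxyphenyl]-7-methoxy-4H-chromen-4-one
Conditions: BnBr (4.5 equiv), K2CO3, n-Bu4NI (cat.), DMF, 70 °C, Ar
Reagents that add atoms: benzyl bromide, BrCc1ccccc1
Why: Threefold Williamson ether synthesis; the hydrogen-bonded hydroxyl at C5 needs excess reagent and heat, and the inert atmosphere protects the 5,6-diol from oxidation in base. All oxygens that must end free now carry the same hydrogenolysable group, so steps 7 and 8 together buy a neutral final deprotection.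

Step 9
Reactants: 15 5,6-bis(benzyloxy)-2-[3-(benzyloxy)-4-methoxyphenyl]-7-methoxy-4H-chromen-4-one
Product: 17 (2S)-5,6-bis(benzyloxy)-2-[3-(benzyloxy)-4-methoxyphenyl]-7-methoxy-2,3-dihydro-4H-chromen-4-one, via cis-flavan-4-ol 16 (not isolated)
Conditions: H2 (100 bar), Ru(cod)(2-methylallyl)2 (5 mol %), SINpEt·HBF4 [1,3-bis(1-(1-naphthyl)ethyl)imidazolinium BF4, enantiomer that gives 2S] (10 mol %), KOt-Bu (15 mol %), toluene, 25 °C; then DMP, CH2Cl2, 0 °C to rt
Reagents that add atoms: none
Why: Asymmetric hydrogenation of the flavone C2=C3 bond with the catalyst formed from Ru(cod)(2-methylallyl)2 and a chiral N-heterocyclic carbene, a known reaction of flavones; the C2 stereocentre is set by the ligand, which directs hydrogen to one face of the planar pyranone. Ketone that is reduced further to the cis alcohol 16 is returned to 17 by Dess–Martin oxidation, which does not touch C2, and the benzyl ethers are not expected to be cleaved by this homogeneous catalyst.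

Step 10
Reactants: 17 (2S)-5,6-bis(benzyloxy)-2-[3-(benzyloxy)-4-methoxyphenyl]-7-methoxy-2,3-dihydro-4H-chromen-4-one
Product: 20 (2R,3R)-5,6-bis(benzyloxy)-2-[3-(benzyloxy)-4-methoxyphenyl]-3-hydroxy-7-methoxy-2,3-dihydro-4H-chromen-4-one, via silyl enol ether 18 (not isolated), via silyloxy epoxide 19 (not isolated)
Conditions: TMSOTf, Et3N, CH2Cl2, 0 °C; then DMDO, acetone/CH2Cl2, −40 to 0 °C; then aq. citric acid, THF, 0 °C
Reagents that add atoms: dimethyldioxirane, CC1(C)OO1 (the oxygen at C3); trimethylsilyl triflate, C[Si](C)(C)OS(=O)(=O)C(F)(F)F (silyl group of 18 and 19 only, lost before 20)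
Why: Soft enolisation followed by Rubottom oxidation; silyl triflate and amine give enol ether 18 without a free enolate, so the C2–O1 bond is not eliminated and C2 is kept. The dioxirane epoxidises the C3=C4 bond on the face opposite the C2 aryl group, and acid opens silyloxy epoxide 19 to the α-ketol, which sets C3 trans to the aryl group (substrate control by C2); the trans isomer is also the thermodynamically preferred one.

Step 11
Reactants: 20 (2R,3R)-5,6-bis(benzyloxy)-2-[3-(benzyloxy)-4-methoxyphenyl]-3-hydroxy-7-methoxy-2,3-dihydro-4H-chromen-4-one
Product: 21 (2R,3R)-5,6-bis(benzyloxy)-2-[3-(benzyloxy)-4-methoxyphenyl]-3,7-dimethoxy-2,3-dihydro-4H-chromen-4-one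
Conditions: Me3OBF4, 1,8-bis(dimethylamino)naphthalene, 4 Å MS, CH2Cl2, 0 °C to rt
Reagents that add atoms: trimethyloxonium tetrafluoroborate, C[O+](C)C.F[B-](F)(F)F
Why: O-alkylation of the neutral alcohol by an oxonium salt, buffered by a hindered amine that is too weak and too slow a base to enolise C3, so ring opening, epimerisation and dehydrogenation to the flavonol should be avoided. No phenol is free at this stage, so only O3 is methylated.

Step 12
Reactants: 21 (2R,3R)-5,6-bis(benzyloxy)-2-[3-(benzyloxy)-4-methoxyphenyl]-3,7-dimethoxy-2,3-dihydro-4H-chromen-4-one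
Product: 22 (2R,3R)-5,6-dihydroxy-2-(3-hydroxy-4-methoxyphenyl)-3,7-dimethoxy-2,3-dihydro-4H-chromen-4-one
Conditions: H2 (1 atm), 10% Pd/C, EtOAc/MeOH, rt, degassed solvents, work-up under Ar
Reagents that add atoms: none
Why: Hydrogenolysis of three aryl benzyl ethers under neutral conditions; the methyl ethers, the ketone and both stereocentres are not addressed, and the reaction is stopped at the calculated hydrogen uptake to spare the benzylic C2–O1 bond.

## Compound list

1 | syringaldehyde (4-hydroxy-3,5-dimethoxybenzaldehyde) | COc1cc(C=O)cc(OC)c1O | starting material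
2 | 4-(benzyloxy)-3,5-dimethoxybenzaldehyde | COc1cc(C=O)cc(OC)c1OCc1ccccc1 | intermediate
3 | 4-(benzyloxy)-3,5-dimethoxyphenyl formate | COc1cc(OC=O)cc(OC)c1OCc1ccccc1 | intermediate (not isolated)
4 | 4-(benzyloxy)-3,5-dimethoxyphenol | COc1cc(O)cc(OC)c1OCc1ccccc1 | intermediate
5 | 4-(benzyloxy)-2-iodo-3,5-dimethoxyphenol | COc1cc(O)c(I)c(OC)c1OCc1ccccc1 | intermediate
6 | isovanillin (3-hydroxy-4-methoxybenzaldehyde) | COc1ccc(C=O)cc1O | starting material
7 | 3-(benzyloxy)-4-methoxybenzaldehyde | COc1ccc(C=O)cc1OCc1ccccc1 | intermediate
8 | dimethyl (1-diazo-2-oxopropyl)phosphonate | COP(=O)(OC)C(=[N+]=[N-])C(C)=O | starting material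
9 | 2-(benzyloxy)-4-ethynyl-1-methoxybenzene | COc1ccc(C#C)cc1OCc1ccccc1 | intermediate
10 | carbon monoxide | [C-]#[O+] | starting material
11 | 1-[3-(benzyloxy)-6-hydroxy-2,4-dimethoxyphenyl]-3-[3-(benzyloxy)-4-methoxyphenyl]prop-2-yn-1-one | COc1ccc(C#CC(=O)c2c(O)cc(OC)c(OCc3ccccc3)c2OC)cc1OCc1ccccc1 | intermediate (not isolated)
12 | 1-[3-(benzyloxy)-6-hydroxy-2,4-dimethoxyphenyl]-3-[3-(benzyloxy)-4-methoxyphenyl]-3-(diethylamino)prop-2-en-1-one (double-bond geometry not defined) | CCN(CC)C(=CC(=O)c1c(O)cc(OC)c(OCc2ccccc2)c1OC)c1ccc(OC)c(OCc2ccccc2)c1 | intermediate (not isolated)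
13 | 6-(benzyloxy)-2-[3-(benzyloxy)-4-methoxyphenyl]-5,7-dimethoxy-4H-chromen-4-one | COc1ccc(-c2cc(=O)c3c(OC)c(OCc4ccccc4)c(OC)cc3o2)cc1OCc1ccccc1 | intermediate
14 | 5,6-dihydroxy-2-(3-hydroxy-4-methoxyphenyl)-7-methoxy-4H-chromen-4-one | COc1ccc(-c2cc(=O)c3c(O)c(O)c(OC)cc3o2)cc1O | intermediate
15 | 5,6-bis(benzyloxy)-2-[3-(benzyloxy)-4-methoxyphenyl]-7-methoxy-4H-chromen-4-one | COc1ccc(-c2cc(=O)c3c(OCc4ccccc4)c(OCc4ccccc4)c(OC)cc3o2)cc1OCc1ccccc1 | intermediate
16 | (2S,4S)-5,6-bis(benzyloxy)-2-[3-(benzyloxy)-4-methoxyphenyl]-7-methoxy-3,4-dihydro-2H-chromen-4-ol (2,4-cis) | COc1ccc([C@H]2Oc3cc(OC)c(OCc4ccccc4)c(OCc4ccccc4)c3[C@@H](O)C2)cc1OCc1ccccc1 | intermediate (not isolated)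
17 | (2S)-5,6-bis(benzyloxy)-2-[3-(benzyloxy)-4-methoxyphenyl]-7-methoxy-2,3-dihydro-4H-chromen-4-one | COc1ccc([C@H]2Oc3cc(OC)c(OCc4ccccc4)c(OCc4ccccc4)c3C(=O)C2)cc1OCc1ccccc1 | intermediate
18 | (2S)-5,6-bis(benzyloxy)-2-[3-(benzyloxy)-4-methoxyphenyl]-7-methoxy-4-[(trimethylsilyl)oxy]-2H-chromene | COc1ccc([C@H]2Oc3cc(OC)c(OCc4ccccc4)c(OCc4ccccc4)c3C(O[Si](C)(C)C)=C2)cc1OCc1ccccc1 | intermediate (not isolated)
19 | 3,4-epoxide of 18: 5,6-bis(benzyloxy)-2-[3-(benzyloxy)-4-methoxyphenyl]-3,4-epoxy-7-methoxy-4-[(trimethylsilyl)oxy]chromane, C2 as in 18, oxirane oxygen on the face opposite the C2 aryl group | COc1ccc([C@H]2Oc3cc(OC)c(OCc4ccccc4)c(OCc4ccccc4)c3[C@]5(O[Si](C)(C)C)O[C@H]25)cc1OCc1ccccc1 | intermediate (not isolated)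
20 | (2R,3R)-5,6-bis(benzyloxy)-2-[3-(benzyloxy)-4-methoxyphenyl]-3-hydroxy-7-methoxy-2,3-dihydro-4H-chromen-4-one (2,3-trans) | COc1ccc([C@H]2Oc3cc(OC)c(OCc4ccccc4)c(OCc4ccccc4)c3C(=O)[C@@H]2O)cc1OCc1ccccc1 | intermediate
21 | (2R,3R)-5,6-bis(benzyloxy)-2-[3-(benzyloxy)-4-methoxyphenyl]-3,7-dimethoxy-2,3-dihydro-4H-chromen-4-one (2,3-trans) | COc1ccc([C@H]2Oc3cc(OC)c(OCc4ccccc4)c(OCc4ccccc4)c3C(=O)[C@@H]2OC)cc1OCc1ccccc1 | intermediate
22 | (2R,3R)-5,6-dihydroxy-2-(3-hydroxy-4-methoxyphenyl)-3,7-dimethoxy-2,3-dihydro-4H-chromen-4-one (2,3-trans) | COc1ccc([C@H]2Oc3cc(OC)c(O)c(O)c3C(=O)[C@@H]2OC)cc1O | target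

## Step count and least certain steps

Total: 12 steps. Longest linear sequence: 10 steps (steps 1, 2, 3, 6, 7, 8, 9, 10, 11, 12, from 1); the ring B branch (steps 4 and 5) joins at step 6.

Step 6 (key step). Most likely to go wrong: direct, non-carbonylative coupling followed by closure to a 2-arylbenzofuran, or capture of the aroylpalladium species by diethylamine. The iodide is flanked by two oxygen substituents and is electron-rich, so oxidative addition and CO insertion are slow compared with these side reactions. Fallback, from 4 and 9, back to the route at 13, with the carbonyl carbon brought in as a formyl group instead of CO: magnesium-mediated ortho-formylation of 4 (MgCl2, Et3N, paraformaldehyde, MeCN, reflux) should give 3-(benzyloxy)-6-hydroxy-2,4-dimethoxybenzaldehyde F1. Alkyne 9 is deprotonated with n-BuLi to lithium [3-(benzyloxy)-4-methoxyphenyl]ethynide F2, and an excess is added to F1 (THF, −78 to 0 °C) to give the racemic propargylic alcohol 4-(benzyloxy)-2-{3-[3-(benzyloxy)-4-methoxyphenyl]-1-hydroxyprop-2-yn-1-yl}-3,5-dimethoxyphenol F3. MnO2 in CH2Cl2 oxidises F3 to ynone 11, and Et2NH in EtOH closes it through 12 to 13.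

Step 9. Most likely to go wrong: low conversion or poor facial discrimination. The peri benzyloxy group at C5 and the many ether oxygens crowd and coordinate the ruthenium centre, and partial arene reduction is possible at this pressure. Fallback, from 15, back at 17, replacing catalyst control by kinetic resolution: conjugate reduction with LiBH(s-Bu)3 (THF, −78 °C) should give racemic 5,6-bis(benzyloxy)-2-[3-(benzyloxy)-4-methoxyphenyl]-7-methoxy-2,3-dihydro-4H-chromen-4-one F4. Asymmetric transfer hydrogenation with RhCl(Cp*)(TsDPEN) (the enantiomer that reduces the 2R ketone faster; HCO2H/Et3N, EtOAc, rt, to just over half conversion) would leave the 2S ketone 17 and convert the other enantiomer into (2R,4R)-5,6-bis(benzyloxy)-2-[3-(benzyloxy)-4-methoxyphenyl]-7-methoxy-3,4-dihydro-2H-chromen-4-ol F5, which is separated by chromatography. At most half of the material is carried on.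

Step 10. Most likely to go wrong: incomplete silylation or hydrolysis of the labile enol ether before oxidation, because the silyloxy group at C4 is crowded by the peri benzyloxy group at C5, and some loss of trans selectivity. Fallback, from 17, back at 20, with oxygen transfer to a metal enolate instead of epoxidation of an enol ether: deprotonation with KN(SiMe3)2 (THF, −78 °C) gives the potassium enolate of 17 F6. The endocyclic enolate is poorly aligned for expulsion of O1 at this temperature, and it is oxidised in the flask by 2-(phenylsulfonyl)-3-phenyloxaziridine from the face opposite the aryl group; a cold NH4Cl quench gives 20.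

Step 11. Most likely to go wrong: slow alkylation of the hindered α-hydroxyl, which is hydrogen-bonded to the carbonyl, so that long exposure to the amine allows epimerisation at C3 or dehydrogenation to the flavonol. Fallback, from 20, back at 21, changing the activation from a base-buffered oxonium salt to acid catalysis with no base in the flask: methyl 2,2,2-trichloroacetimidate with catalytic TfOH in CH2Cl2/cyclohexane at rt. No new compound is made.

Step 12. Most likely to go wrong: over-reduction by hydrogenolysis of the benzylic C2–O1 bond once the benzyl ethers are gone, and air oxidation of the 5,6-dihydroxy ring during work-up. Fallback, from 21, back at 22, replacing hydrogen and palladium by Lewis-acid debenzylation: BCl3 and pentamethylbenzene in CH2Cl2, held at −78 °C and quenched cold; at this temperature benzyl ethers are cleaved while methyl ethers, including the one at C3, are expected to remain. No new compound is made.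

## Further compounds

F1 | step 6 | 3-(benzyloxy)-6-hydroxy-2,4-dimethoxybenzaldehyde | COc1cc(O)c(C=O)c(OC)c1OCc1ccccc1
F2 | step 6 | lithium [3-(benzyloxy)-4-methoxyphenyl]ethynide | [Li+].[C-]#Cc1ccc(OC)c(OCc2ccccc2)c1
F3 | step 6 | 4-(benzyloxy)-2-{3-[3-(benzyloxy)-4-methoxyphenyl]-1-hydroxyprop-2-yn-1-yl}-3,5-dimethoxyphenol (racemic) | COc1ccc(C#CC(O)c2c(O)cc(OC)c(OCc3ccccc3)c2OC)cc1OCc1ccccc1
F4 | step 9 | racemic 5,6-bis(benzyloxy)-2-[3-(benzyloxy)-4-methoxyphenyl]-7-methoxy-2,3-dihydro-4H-chromen-4-one | COc1ccc(C2Oc3cc(OC)c(OCc4ccccc4)c(OCc4ccccc4)c3C(=O)C2)cc1OCc1ccccc1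
F5 | step 9 | (2R,4R)-5,6-bis(benzyloxy)-2-[3-(benzyloxy)-4-methoxyphenyl]-7-methoxy-3,4-dihydro-2H-chromen-4-ol | COc1ccc([C@@H]2Oc3cc(OC)c(OCc4ccccc4)c(OCc4ccccc4)c3[C@H](O)C2)cc1OCc1ccccc1
F6 | step 10 | potassium enolate of 17 (potassium (2S)-5,6-bis(benzyloxy)-2-[3-(benzyloxy)-4-methoxyphenyl]-7-methoxy-2H-chromen-4-olate) | COc1ccc([C@H]2Oc3cc(OC)c(OCc4ccccc4)c(OCc4ccccc4)c3C([O-])=C2)cc1OCc1ccccc1.[K+]
F0 | step 11 | none | none
F0 | step 12 | none | none
A1 | alternative 1 | 2-diazo-1-[2,3,4-trimethoxy-6-(triisopropylsilyloxy)phenyl]ethan-1-one | COc1cc(O[Si](C(C)C)(C(C)C)C(C)C)c(C(=O)C=[N+]=[N-])c(OC)c1OC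
A2 | alternative 1 | (2R,3S)-3-[3-(benzyloxy)-4-methoxyphenyl]-3-hydroxy-2-methoxy-1-[2,3,4-trimethoxy-6-(triisopropylsilyloxy)phenyl]propan-1-one | COc1ccc([C@H](O)[C@@H](OC)C(=O)c2c(O[Si](C(C)C)(C(C)C)C(C)C)cc(OC)c(OC)c2OC)cc1OCc1ccccc1
A3 | alternative 2 | 4-(benzyloxy)-3-methoxycyclobut-2-en-1-one | COC1=CC(=O)C1OCc1ccccc1
A4 | alternative 2 | [(5-[3-(benzyloxy)-4-methoxyphenyl]-5-[(tert-butyldimethylsilyl)oxy]-4-methoxy-3-[(triethylsilyl)oxy]pent-1-yn-1-yl)oxy]tri(propan-2-yl)silane (C4 and C5 configured as in A5, C3 epimer mixture) | CC(C)[Si](OC#CC(O[Si](CC)(CC)CC)[C@H](OC)[C@@H](O[Si](C)(C)C(C)(C)C)c1ccc(OC)c(OCc2ccccc2)c1)(C(C)C)C(C)C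
A5 | alternative 2 | pentasubstituted ring A phenol carrying the C2–C4 chain (C4 epimer mixture) | Oc1c(C(O[Si](CC)(CC)CC)[C@H](OC)[C@@H](O[Si](C)(C)C(C)(C)C)c2ccc(OC)c(OCc3ccccc3)c2)c(O[Si](C(C)C)(C(C)C)C(C)C)cc(OC)c1OCc1ccccc1
A6 | alternative 3 | (2R,3R)-3-[3-(benzyloxy)-4-methoxyphenyl]-1-(2,3-dihydroxy-4-methoxyphenyl)-3-hydroxy-2-methoxypropan-1-one | COc1ccc([C@@H](O)[C@@H](OC)C(=O)c2ccc(OC)c(O)c2O)cc1OCc1ccccc1
A7 | alternative 3 | 3-{(2R,3R)-3-[3-(benzyloxy)-4-methoxyphenyl]-3-hydroxy-2-methoxypropanoyl}-6-methoxycyclohexa-3,5-diene-1,2-dione | COc1ccc([C@@H](O)[C@@H](OC)C(=O)C2=CC=C(OC)C(=O)C2=O)cc1OCc1ccccc1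
A8 | alternative 3 | (2R,3R)-2-[3-(benzyloxy)-4-methoxyphenyl]-5,6-dihydroxy-3,7-dimethoxychroman-4-one | COc1ccc([C@H]2Oc3cc(OC)c(O)c(O)c3C(=O)[C@@H]2OC)cc1OCc1ccccc1
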